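The route disconnects the aryl ether bond O1–C8a of the lower flavan-3-ol unit with reversed polarity, C8a being the electrophile. In ring A this carbon lies between C4a (bearing the C4 methylene) and C8 (bearing C4 of the upper flavan), with the C5 and C7 oxygens meta to it. A fluorine at C8a first flanks the two lithiation sites that attach the C2–C3–C4 chain and the upper unit (made by ortho-quinone methide cycloaddition), then is displaced by the C2 alkoxide. This intramolecular SNAr closes ring C with retention at C2 and C3, fixing 2,3-trans geometry and the 4→8 linkage. Its precursor is an open-chain anti 2-benzyloxy-1-ol carrying the complete upper flavan.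

Key step: step 12

Assumption: in step 10 the phosphoric acid is taken to control the facial selectivity; which of its enantiomers delivers the (2S,4S) adduct is not asserted.
Remark: locants O1, C2, C3, C4, C4a, C5 to C8 and C8a refer to the lower flavan-3-ol unit of the target.

Step 1
Reactants: 1 1,3,5-trifluorobenzene
Product: 3 1,3-bis(benzyloxy)-5-fluorobenzene, via mono-benzyl ether 2 (not isolated)
Conditions: BnOH (2.1 equiv), NaH (2.2 equiv), NMP, 0 °C then 100 °C
Reagents that add atoms: benzyl alcohol, OCc1ccccc1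
Why: Twofold nucleophilic aromatic substitution (SNAr) by sodium benzyloxide, in which each fluorine is activated inductively by the other two and the third substitution is held back by the stoichiometry and by the loss of those activating fluorines.

Step 2
Reactants: 3 1,3-bis(benzyloxy)-5-fluorobenzene
Product: 5 1,5-bis(benzyloxy)-2,4-dibromo-3-fluorobenzene, via monobromide 4 (not isolated)
Conditions: N-bromosuccinimide (2.05 equiv), MeCN, 0 °C to rt, dark
Reagents that add atoms: N-bromosuccinimide, O=C1CCC(=O)N1Br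
Why: Electrophilic aromatic bromination should go twice to the equivalent positions next to fluorine, each para to one benzyloxy group and ortho to the other, while the position between the two benzyloxy groups has no para donor and is the most hindered.

Step 3
Reactants: 6 3,4-bis(benzyloxy)benzaldehyde
Product: 7 racemic 1-[3,4-bis(benzyloxy)phenyl]prop-2-en-1-ol
Conditions: CH2=CHMgBr, THF, 0 °C; then H2O
Reagents that add atoms: vinylmagnesium bromide, C=C[Mg]Br
Why: Grignard 1,2-addition to the aldehyde gives the racemic secondary allylic alcohol required for the kinetic resolution that follows.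

Step 4
Reactants: 7 racemic 1-[3,4-bis(benzyloxy)phenyl]prop-2-en-1-ol
Product: 8 (R)-[3,4-bis(benzyloxy)phenyl][(2S)-oxiran-2-yl]methanol
Conditions: Ti(OiPr)4 (0.2 equiv), D-(−)-diisopropyl tartrate (0.25 equiv), t-BuOOH (0.45 equiv), 4 Å molecular sieves, CH2Cl2, −20 °C
Reagents that add atoms: tert-butyl hydroperoxide, CC(C)(C)OO
Why: Sharpless kinetic resolution of a secondary allylic alcohol, in which the D-(−)-tartrate catalyst epoxidises the fast-reacting (S)-alcohol on the face that gives the erythro (anti) epoxy alcohol, so that tartrate and carbinol centre together set the new oxirane centre as S while the slow (R)-alcohol is left behind and separated.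

Step 5
Reactants: 8 (R)-[3,4-bis(benzyloxy)phenyl][(2S)-oxiran-2-yl]methanol
Product: 9 tert-butyldimethylsilyl ether of 8
Conditions: TBSCl, imidazole, DMF, rt
Reagents that add atoms: tert-butyldimethylsilyl chloride, CC(C)(C)[Si](C)(C)Cl
Why: Imidazole-promoted silylation protects the benzylic hydroxyl without generating an alkoxide, which avoids Payne rearrangement of the epoxy alcohol.

Step 6
Reactants: 5 1,5-bis(benzyloxy)-2,4-dibromo-3-fluorobenzene; 9 silyl-protected epoxy alcohol
Product: 11 (1R,2S)-3-[4,6-bis(benzyloxy)-3-bromo-2-fluorophenyl]-1-[3,4-bis(benzyloxy)phenyl]-1-(silyloxy)propan-2-ol, via aryllithium 10 (not isolated)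
Conditions: 5 (1.3 equiv), n-BuLi (1.25 equiv), THF, −78 °C; then 9, BF3·OEt2, −78 °C; then H2O
Reagents that add atoms: none
Why: Bromine–lithium exchange at one of the two equivalent bromides gives an ortho-fluoro aryllithium that is stable at −78 °C, and its BF3-assisted SN2 opening of the oxirane at the unsubstituted carbon forms the C4a–C4 bond and leaves both stereocentres untouched.

Step 7
Reactants: 11 bromo fluoro silyloxy alcohol
Product: 12 2-O-benzyl ether of 11
Conditions: 2-benzyloxy-1-methylpyridinium triflate (2 equiv), MgO (2 equiv), PhCF3, 85 °C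
Reagents that add atoms: 2-benzyloxy-1-methylpyridinium triflate, C[n+]1ccccc1OCc1ccccc1.[O-]S(=O)(=O)C(F)(F)F
Why: Benzyl transfer from the pyridinium salt (Dudley benzylation) runs under neutral conditions, so no alkoxide is formed next to the silyl ether (no silyl migration) or near the aryl fluoride (no premature five-membered SNAr closure by this oxygen).

Step 8
Reactants: 12 benzyl ether bromide; 13 4-(benzyloxy)-2-hydroxybenzaldehyde
Product: 16 ortho-hydroxybenzhydrol (both carbinol epimers), via aryllithium 14 (not isolated), via lithium phenoxide 15 (not isolated)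
Conditions: 13, LiN(SiMe3)2 (1.0 equiv), THF, −78 °C; separately 12, n-BuLi (1.05 equiv), THF, −78 °C; phenoxide solution added to the aryllithium, −78 to −40 °C; then H2O
Reagents that add atoms: none
Why: Bromine–lithium exchange at the remaining bromide (again flanked by fluorine and benzyloxy) followed by 1,2-addition to the aldehyde, whose phenol is masked in situ as its lithium salt, should give the benzhydrol as an epimer mixture that is inconsequential because this carbon becomes trigonal in step 10.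

Step 9
Reactants: 6 3,4-bis(benzyloxy)benzaldehyde
Product: 17 1,2-bis(benzyloxy)-4-ethenylbenzene
Conditions: Ph3PCH3Br, KOtBu, THF, 0 °C to rt
Reagents that add atoms: methyltriphenylphosphonium bromide, C[P+](c1ccccc1)(c1ccccc1)c1ccccc1.[Br-]
Why: Wittig methylenation of the aldehyde with the non-stabilised ylide gives the electron-rich styrene.

Step 10
Reactants: 16 ortho-hydroxybenzhydrol; 17 1,2-bis(benzyloxy)-4-ethenylbenzene
Product: 19 (2S,4S)-2,4-cis-chroman cycloadduct, via ortho-quinone methide 18 (not isolated)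
Conditions: TRIP [3,3'-bis(2,4,6-triisopropylphenyl)-1,1'-binaphthyl-2,2'-diyl hydrogen phosphate] (10 mol %, enantiomer chosen for the 2S,4S adduct), 17 (2 equiv), 4 Å molecular sieves, toluene, 0 °C to rt
Reagents that add atoms: none
Why: Acid-catalysed dehydration gives ortho-quinone methide 18, which should undergo an inverse-electron-demand oxa-[4+2] cycloaddition (hetero-Diels–Alder) with the styrene (CH2 terminus to the methide carbon, oxygen to the benzylic carbon), the endo approach giving the 2,4-cis chroman and the ion-paired chiral phosphate shielding one face of the methide to set C4 as S and with it C2 as S, the minor cis diastereomer being removed by chromatography.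

Step 11
Reactants: 19 chroman cycloadduct
Product: 20 (1R,2S)-2-(benzyloxy)propan-1-ol bearing the fluoroarene and the upper flavan
Conditions: Bu4NF, THF, 0 °C to rt
Reagents that add atoms: none
Why: Fluoride-mediated cleavage of the silyl ether frees the benzylic hydroxyl as the only hydroxyl group in the molecule, the benzyl ethers and the aryl fluoride being inert at room temperature.

Step 12
Reactants: 20 fluoro alcohol
Product: 22 octa-O-benzyl ether of the target, via potassium alkoxide 21 (not isolated)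
Conditions: KH (1.5 equiv), 18-crown-6 (0.2 equiv), THF, 0 to 65 °C
Reagents that add atoms: none
Why: KH deprotonates the only hydroxyl group (the benzylic one, future O1) to potassium alkoxide 21, which attacks the fluorine-bearing ring-A carbon (future C8a) intramolecularly and expels fluoride in an addition–elimination (SNAr) that forms the O1–C8a bond. The closest known reaction type is the intramolecular SNAr etherification of an alkoxide with an aryl fluoride that lacks nitro-type activation, as used for chroman and flavan-3-ol ring closure in the reverse-polarity sense. Ring C is closed by a 6-exo-trig ipso attack at the aromatic carbon, the developing negative charge at C4a, C6 and C8 being stabilised inductively by the benzyloxy groups at C5 and C7, which are meta to the reacting carbon and so do not deactivate it by resonance. No stereocentre is created: no bond to C2 or C3 is broken and the benzylic carbon never becomes cationic, so the (1R,2S) anti arrangement set in step 4 is carried over unchanged as the 2,3-trans (2R,3S) pyran. The step needs six- over five-membered closure, secured by the benzyl ether on the neighbouring oxygen, and a single site of attack, secured by the lone fluorine that sits between the C4 chain and the upper flavan and so also fixes the 4→8 linkage. With no hydrogen ortho to fluorine an aryne pathway is excluded, and 18-crown-6 frees the alkoxide from its potassium ion to give the nucleophilicity needed at this doubly ortho-substituted carbon.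

Step 13
Reactants: 22 octa-O-benzyl ether of the target
Product: 23 CNP0227165.3
Conditions: H2 (1 atm), Pd(OH)2/C, THF–MeOH 1:1, rt
Reagents that add atoms: none
Why: Hydrogenolysis of all eight benzyl ethers over Pd(OH)2 on carbon under neutral conditions, the standard deprotection of benzylated proanthocyanidins, should leave the interflavan bond, both pyran rings and all four stereocentres untouched.

Compound list
1 | 1,3,5-trifluorobenzene | Fc1cc(F)cc(F)c1 | starting material
2 | 1-(benzyloxy)-3,5-difluorobenzene | Fc1cc(F)cc(OCc2ccccc2)c1 | intermediate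
3 | 1,3-bis(benzyloxy)-5-fluorobenzene | Fc1cc(OCc2ccccc2)cc(OCc2ccccc2)c1 | intermediate
4 | 1,5-bis(benzyloxy)-2-bromo-3-fluorobenzene | Fc1cc(OCc2ccccc2)cc(OCc2ccccc2)c1Br | intermediate
5 | 1,5-bis(benzyloxy)-2,4-dibromo-3-fluorobenzene | Fc1c(Br)c(OCc2ccccc2)cc(OCc2ccccc2)c1Br | intermediate
6 | 3,4-bis(benzyloxy)benzaldehyde | O=Cc1ccc(OCc2ccccc2)c(OCc2ccccc2)c1 | starting material
7 | racemic 1-[3,4-bis(benzyloxy)phenyl]prop-2-en-1-ol | OC(C=C)c1ccc(OCc2ccccc2)c(OCc2ccccc2)c1 | intermediate
8 | (R)-[3,4-bis(benzyloxy)phenyl][(2S)-oxiran-2-yl]methanol (erythro epoxy alcohol) | O[C@H](c1ccc(OCc2ccccc2)c(OCc2ccccc2)c1)[C@@H]1CO1 | intermediate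
9 | tert-butyl{(R)-[3,4-bis(benzyloxy)phenyl][(2S)-oxiran-2-yl]methoxy}dimethylsilane | CC(C)(C)[Si](C)(C)O[C@H](c1ccc(OCc2ccccc2)c(OCc2ccccc2)c1)[C@@H]1CO1 | intermediate
10 | [4,6-bis(benzyloxy)-3-bromo-2-fluorophenyl]lithium | [Li]c1c(F)c(Br)c(OCc2ccccc2)cc1OCc1ccccc1 | intermediate
11 | (1R,2S)-3-[4,6-bis(benzyloxy)-3-bromo-2-fluorophenyl]-1-[3,4-bis(benzyloxy)phenyl]-1-[(tert-butyldimethylsilyl)oxy]propan-2-ol | Brc1c(OCc2ccccc2)cc(OCc2ccccc2)c(C[C@H](O)[C@H](O[Si](C)(C)C(C)(C)C)c2ccc(OCc3ccccc3)c(OCc3ccccc3)c2)c1F | intermediate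
12 | [(1R,2S)-2-(benzyloxy)-3-[4,6-bis(benzyloxy)-3-bromo-2-fluorophenyl]-1-[3,4-bis(benzyloxy)phenyl]propoxy](tert-butyl)dimethylsilane | Brc1c(OCc2ccccc2)cc(OCc2ccccc2)c(C[C@H](OCc2ccccc2)[C@H](O[Si](C)(C)C(C)(C)C)c2ccc(OCc3ccccc3)c(OCc3ccccc3)c2)c1F | intermediate
13 | 4-(benzyloxy)-2-hydroxybenzaldehyde | O=Cc1ccc(OCc2ccccc2)cc1O | starting material
14 | aryllithium of 12 (lithium in place of bromine) | [Li]c1c(OCc2ccccc2)cc(OCc2ccccc2)c(C[C@H](OCc2ccccc2)[C@H](O[Si](C)(C)C(C)(C)C)c2ccc(OCc3ccccc3)c(OCc3ccccc3)c2)c1F | intermediate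
15 | lithium 5-(benzyloxy)-2-formylphenolate | [Li+].[O-]c1cc(OCc2ccccc2)ccc1C=O | intermediate
16 | {3-[(2S,3R)-2-(benzyloxy)-3-[3,4-bis(benzyloxy)phenyl]-3-[(tert-butyldimethylsilyl)oxy]propyl]-4,6-bis(benzyloxy)-2-fluorophenyl}[4-(benzyloxy)-2-hydroxyphenyl]methanol, both epimers at the carbinol carbon | OC(c1ccc(OCc2ccccc2)cc1O)c1c(OCc2ccccc2)cc(OCc2ccccc2)c(C[C@H](OCc2ccccc2)[C@H](O[Si](C)(C)C(C)(C)C)c2ccc(OCc3ccccc3)c(OCc3ccccc3)c2)c1F | intermediate
17 | 1,2-bis(benzyloxy)-4-ethenylbenzene | C=Cc1ccc(OCc2ccccc2)c(OCc2ccccc2)c1 | intermediate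
18 | ortho-quinone methide from 16: 3-(benzyloxy)-6-(arylmethylidene)cyclohexa-2,4-dien-1-one, aryl as in 16 | O=C1C=C(OCc2ccccc2)C=CC1=Cc1c(OCc2ccccc2)cc(OCc2ccccc2)c(C[C@H](OCc2ccccc2)[C@H](O[Si](C)(C)C(C)(C)C)c2ccc(OCc3ccccc3)c(OCc3ccccc3)c2)c1F | intermediate
19 | (2S,4S)-7-(benzyloxy)-2-[3,4-bis(benzyloxy)phenyl]-4-{3-[(2S,3R)-2-(benzyloxy)-3-[3,4-bis(benzyloxy)phenyl]-3-[(tert-butyldimethylsilyl)oxy]propyl]-4,6-bis(benzyloxy)-2-fluorophenyl}chromane | c1ccccc1COc1ccc2c(c1)O[C@H](c1ccc(OCc3ccccc3)c(OCc3ccccc3)c1)C[C@@H]2c1c(OCc2ccccc2)cc(OCc2ccccc2)c(C[C@H](OCc2ccccc2)[C@H](O[Si](C)(C)C(C)(C)C)c2ccc(OCc3ccccc3)c(OCc3ccccc3)c2)c1F | intermediate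
20 | (1R,2S)-2-(benzyloxy)-3-{4,6-bis(benzyloxy)-3-[(2S,4S)-7-(benzyloxy)-2-[3,4-bis(benzyloxy)phenyl]chroman-4-yl]-2-fluorophenyl}-1-[3,4-bis(benzyloxy)phenyl]propan-1-ol | c1ccccc1COc1ccc2c(c1)O[C@H](c1ccc(OCc3ccccc3)c(OCc3ccccc3)c1)C[C@@H]2c1c(OCc2ccccc2)cc(OCc2ccccc2)c(C[C@H](OCc2ccccc2)[C@H](O)c2ccc(OCc3ccccc3)c(OCc3ccccc3)c2)c1F | intermediate
21 | potassium alkoxide of 20 | [K+].c1ccccc1COc1ccc2c(c1)O[C@H](c1ccc(OCc3ccccc3)c(OCc3ccccc3)c1)C[C@@H]2c1c(OCc2ccccc2)cc(OCc2ccccc2)c(C[C@H](OCc2ccccc2)[C@H]([O-])c2ccc(OCc3ccccc3)c(OCc3ccccc3)c2)c1F | intermediate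
22 | (2R,3S)-3,5,7-tris(benzyloxy)-2-[3,4-bis(benzyloxy)phenyl]-8-{(2S,4S)-7-(benzyloxy)-2-[3,4-bis(benzyloxy)phenyl]chroman-4-yl}chromane | c1ccccc1COc1ccc2c(c1)O[C@H](c1ccc(OCc3ccccc3)c(OCc3ccccc3)c1)C[C@@H]2c1c(OCc2ccccc2)cc(OCc2ccccc2)c2c1O[C@H](c1ccc(OCc3ccccc3)c(OCc3ccccc3)c1)[C@@H](OCc1ccccc1)C2 | intermediate
23 | (2R,3S)-2-(3,4-dihydroxyphenyl)-8-[(2S,4S)-2-(3,4-dihydroxyphenyl)-7-hydroxychroman-4-yl]chromane-3,5,7-triol (CNP0227165.3) | Oc1ccc2c(c1)O[C@H](c1ccc(O)c(O)c1)C[C@@H]2c1c(O)cc(O)c2c1O[C@H](c1ccc(O)c(O)c1)[C@@H](O)C2 | target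

Total step count: 13.
Longest linear sequence: 10 steps (from aldehyde 6 through steps 3, 4, 5, 6, 7, 8, 10, 11, 12 and 13).

Steps most likely to fail

1. Step 12. Substitution at the fluorinated carbon, which is flanked by two ortho carbon substituents (one of them the bulky flavan-4-yl group), may be too slow, so that base-induced decomposition of the alkoxide overtakes ring closure. The fallback sets out from 12 and comes back at 22; it closes the same ring earlier, while the neighbouring carbon still carries the small, inductively activating bromine. Bu4NF on 12 should give the bromo fluoro alcohol F1. KH with 18-crown-6 should convert it through its potassium alkoxide F2 into the 8-bromochromane F3. Bromine–lithium exchange (n-BuLi, THF, −78 °C) should give the 8-lithiochromane F4, which adds to lithium phenoxide 15 to give the benzhydrol F5. The phosphoric-acid cycloaddition of step 10 (acid enantiomer chosen for 22) with styrene 17 should then run through the ortho-quinone methide F6 to 22.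

2. Step 10. Facial selectivity may be poor if catalyst control is mismatched with the stereocentres and the bulk of the chain-bearing aryl group, and the acid may cause loss of the benzylic silyl ether or oligomerisation of the styrene. The fallback sets out from 5 and comes back at 19; it moves the cycloaddition to the achiral stage. Aryllithium 10 (from 5) is added to 15 to give the racemic benzhydrol F7. The TRIP cycloaddition (using the enantiomer that delivers 2S,4S) with 17 through the ortho-quinone methide F8 should give the bromo fluoro chroman F9, whose enantiomeric purity can be raised by crystallisation. Bromine–lithium exchange to the aryllithium F10 and BF3-assisted opening of epoxide 9 should give the alcohol F11, in which any wrong-handed upper unit is now a separable diastereomer. Benzylation as in step 7 gives 19.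

3. Step 8. Addition of the hindered ortho-fluoro aryllithium to the deactivated phenoxide aldehyde may be slow, so that loss of LiF (aryne formation) or protonation wins on warming. The fallback sets out from 12 and comes back at 16. Aryllithium 14 is trapped at −78 °C with DMF to give the aldehyde F12. Ortho-selective hydroxyalkylation of the bromomagnesium 3-(benzyloxy)phenoxide F13 (from commercial 3-(benzyloxy)phenol and EtMgBr, toluene) with F12 then makes the same carbinol carbon–carbon bond from the phenol side, at the ortho position para to the benzyloxy group, and should give 16.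

Further compounds
F1 | step 12 | (1R,2S)-2-(benzyloxy)-3-[4,6-bis(benzyloxy)-3-bromo-2-fluorophenyl]-1-[3,4-bis(benzyloxy)phenyl]propan-1-ol | Brc1c(OCc2ccccc2)cc(OCc2ccccc2)c(C[C@H](OCc2ccccc2)[C@H](O)c2ccc(OCc3ccccc3)c(OCc3ccccc3)c2)c1F
F2 | step 12 | potassium alkoxide of F1 | [K+].Brc1c(OCc2ccccc2)cc(OCc2ccccc2)c(C[C@H](OCc2ccccc2)[C@H]([O-])c2ccc(OCc3ccccc3)c(OCc3ccccc3)c2)c1F
F3 | step 12 | (2R,3S)-3,5,7-tris(benzyloxy)-2-[3,4-bis(benzyloxy)phenyl]-8-bromochromane | Brc1c(OCc2ccccc2)cc(OCc2ccccc2)c2c1O[C@H](c1ccc(OCc3ccccc3)c(OCc3ccccc3)c1)[C@@H](OCc1ccccc1)C2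
F4 | step 12 | 8-lithio derivative of F3 | [Li]c1c(OCc2ccccc2)cc(OCc2ccccc2)c2c1O[C@H](c1ccc(OCc3ccccc3)c(OCc3ccccc3)c1)[C@@H](OCc1ccccc1)C2
F5 | step 12 | {(2R,3S)-3,5,7-tris(benzyloxy)-2-[3,4-bis(benzyloxy)phenyl]chroman-8-yl}[4-(benzyloxy)-2-hydroxyphenyl]methanol, both carbinol epimers | OC(c1ccc(OCc2ccccc2)cc1O)c1c(OCc2ccccc2)cc(OCc2ccccc2)c2c1O[C@H](c1ccc(OCc3ccccc3)c(OCc3ccccc3)c1)[C@@H](OCc1ccccc1)C2
F6 | step 12 | ortho-quinone methide from F5 | O=C1C=C(OCc2ccccc2)C=CC1=Cc1c(OCc2ccccc2)cc(OCc2ccccc2)c2c1O[C@H](c1ccc(OCc3ccccc3)c(OCc3ccccc3)c1)[C@@H](OCc1ccccc1)C2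
F7 | step 10 | racemic [4,6-bis(benzyloxy)-3-bromo-2-fluorophenyl][4-(benzyloxy)-2-hydroxyphenyl]methanol | OC(c1ccc(OCc2ccccc2)cc1O)c1c(F)c(Br)c(OCc2ccccc2)cc1OCc1ccccc1
F8 | step 10 | ortho-quinone methide from F7 | O=C1C=C(OCc2ccccc2)C=CC1=Cc1c(F)c(Br)c(OCc2ccccc2)cc1OCc1ccccc1
F9 | step 10 | (2S,4S)-7-(benzyloxy)-2-[3,4-bis(benzyloxy)phenyl]-4-[4,6-bis(benzyloxy)-3-bromo-2-fluorophenyl]chromane | c1ccccc1COc1ccc2c(c1)O[C@H](c1ccc(OCc3ccccc3)c(OCc3ccccc3)c1)C[C@@H]2c1c(OCc2ccccc2)cc(OCc2ccccc2)c(Br)c1F
F10 | step 10 | aryllithium of F9 (lithium in place of bromine) | c1ccccc1COc1ccc2c(c1)O[C@H](c1ccc(OCc3ccccc3)c(OCc3ccccc3)c1)C[C@@H]2c1c(OCc2ccccc2)cc(OCc2ccccc2)c([Li])c1F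
F11 | step 10 | (1R,2S)-3-{4,6-bis(benzyloxy)-3-[(2S,4S)-7-(benzyloxy)-2-[3,4-bis(benzyloxy)phenyl]chroman-4-yl]-2-fluorophenyl}-1-[3,4-bis(benzyloxy)phenyl]-1-[(tert-butyldimethylsilyl)oxy]propan-2-ol | c1ccccc1COc1ccc2c(c1)O[C@H](c1ccc(OCc3ccccc3)c(OCc3ccccc3)c1)C[C@@H]2c1c(OCc2ccccc2)cc(OCc2ccccc2)c(C[C@H](O)[C@H](O[Si](C)(C)C(C)(C)C)c2ccc(OCc3ccccc3)c(OCc3ccccc3)c2)c1F
F12 | step 8 | 3-[(2S,3R)-2-(benzyloxy)-3-[3,4-bis(benzyloxy)phenyl]-3-[(tert-butyldimethylsilyl)oxy]propyl]-4,6-bis(benzyloxy)-2-fluorobenzaldehyde | O=Cc1c(OCc2ccccc2)cc(OCc2ccccc2)c(C[C@H](OCc2ccccc2)[C@H](O[Si](C)(C)C(C)(C)C)c2ccc(OCc3ccccc3)c(OCc3ccccc3)c2)c1F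
F13 | step 8 | bromomagnesium 3-(benzyloxy)phenoxide | Br[Mg]Oc1cccc(OCc2ccccc2)c1
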